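**Retrosynthetic overview**
1. Target ⇐ macrocyclic alcohol 10 by acylation of the C4 hydroxyl (ester installed last).
2. The 11-membered ring (the only ring) ⇐ C7–C8 bond by intramolecular B-alkyl Suzuki coupling of a (Z)-vinyl iodide onto a hydroborated terminal alkene (fixes 6Z).
3. (Z)-Vinyl iodide ⇐ iodo-Wittig olefination of a C6 aldehyde; C4–C5 bond and the C4 stereocentre ⇐ catalytic asymmetric acetaldehyde Mukaiyama aldol on an enal.
4. Enal ⇐ one-pot enamine-catalysed α-acetoxylation (sets C1, installs the acetate) and Wittig olefination (2E alkene) of 3,3-dimethylhex-5-enal.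
5. 3,3-Dimethylhex-5-enal ⇐ one-carbon homologation of 2,2-dimethylpent-4-enal.

Ring numbering used throughout: C1 (CH–OAc), C2=C3(Me), C4 (CH–O-aroyl), C5, C6=C7(Me), C8, C9, C10, C11 (CMe2). The target is (1R,2E,4S,6Z).

Assumption: the two non-catalogue reagents (acetyl 2,4,6-trichlorobenzoyl peroxide and (1-iodoethyl)triphenylphosphonium iodide) are prepared beforehand from commercial chemicals and not counted as steps, and the IDPi enantiomer that gives Si-face attack on the enal is the one used.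

**Step 1**
Reactants: 1 2,2-dimethylpent-4-enal
Product: 3 3,3-dimethylhex-5-enal, via enol ether 2 (not isolated)
Conditions: MeOCH2PPh3Cl, KOtBu, THF, 0 °C to rt; then 2 M HCl (aq), THF, rt
Reagents that add atoms: (methoxymethyl)triphenylphosphonium chloride, COC[P+](c1ccccc1)(c1ccccc1)c1ccccc1.[Cl-]; water, O
Why: Wittig methoxymethylenation of the non-enolisable neopentyl aldehyde followed by acid hydrolysis of the enol ether is a standard one-carbon homologation, and the terminal alkene is inert to both operations.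

**Step 2**
Reactants: 3 3,3-dimethylhex-5-enal
Product: 5 (2E,4R)-4-acetoxy-2,5,5-trimethylocta-2,7-dienal, via α-acetoxy aldehyde 4 (not isolated)
Conditions: (S)-α,α-diphenylprolinol trimethylsilyl ether (10 mol%), acetyl 2,4,6-trichlorobenzoyl peroxide (dilute solution), hydroquinone (10 mol%), THF, 0 °C; then 2,6-lutidine, Ph3P=C(Me)CHO, 0 °C to rt
Reagents that add atoms: acetyl 2,4,6-trichlorobenzoyl peroxide, CC(=O)OOC(=O)c1c(Cl)cc(Cl)cc1Cl; 2-(triphenylphosphoranylidene)propanal, CC(C=O)=P(c1ccccc1)(c1ccccc1)c1ccccc1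
Why: Proposed new method: the (E)-enamine of 3 attacks the O–O bond of an unsymmetrical diacyl peroxide at the acetyl-bearing oxygen, because that displaces the far better leaving group (2,4,6-trichlorobenzoate) and the ortho-chlorines shield the other oxygen and the aroyl carbonyl, so acetoxy rather than aroyloxy is transfered anti to the bulky diphenyl(silyloxy)methyl group to give the (S)-α-acetoxy aldehyde (C1 of the target, R after the priority change on olefination); the closest known reaction is the diarylprolinol-silyl-ether-catalysed α-benzoyloxylation of aldehydes with dibenzoyl peroxide, and the labile product is trapped at once by an E-selective Wittig reaction with the stabilised ylide.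

**Step 3**
Reactants: 5 (2E,4R)-4-acetoxy-2,5,5-trimethylocta-2,7-dienal
Product: 6 (3S,4E,6R)-6-acetoxy-3-[(tert-butyldimethylsilyl)oxy]-4,7,7-trimethyldeca-4,9-dienal
Conditions: tert-butyldimethyl(vinyloxy)silane, chiral IDPi (imidodiphosphorimidate) acid (2 mol%), toluene, −60 °C
Reagents that add atoms: tert-butyldimethyl(vinyloxy)silane, C=CO[Si](C)(C)C(C)(C)C
Why: Organocatalytic Mukaiyama aldol of the acetaldehyde enol silane (single aldolisation inside the confined silylium–IDPi ion pair) adds to the Si face of the enal carbonyl under catalyst control, setting C4 as S and delivering the silyl group to the new oxygen.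

**Step 4**
Reactants: 6 (3S,4E,6R)-6-acetoxy-3-[(tert-butyldimethylsilyl)oxy]-4,7,7-trimethyldeca-4,9-dienal
Product: 7 (5R,6E,8S,10Z)-8-[(tert-butyldimethylsilyl)oxy]-11-iodo-4,4,7-trimethyldodeca-1,6,10-trien-5-yl acetate
Conditions: [Ph3PCH(I)CH3]I, NaN(SiMe3)2, THF, −78 to −20 °C
Reagents that add atoms: (1-iodoethyl)triphenylphosphonium iodide, CC(I)[P+](c1ccccc1)(c1ccccc1)c1ccccc1.[I-]
Why: Stork–Zhao-type iodo-Wittig olefination of an aldehyde with the α-iodoethylidene ylide is Z-selective (iodine cis to the chain), is precedented on β-silyloxy aldehydes of exactly this allylic type, and is fast enough at low temperature to spare the acetate.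

**Step 5**
Reactants: 7 (5R,6E,8S,10Z)-8-[(tert-butyldimethylsilyl)oxy]-11-iodo-4,4,7-trimethyldodeca-1,6,10-trien-5-yl acetate
Product: 9 (1R,2E,4S,6Z)-4-[(tert-butyldimethylsilyl)oxy]-3,7,11,11-tetramethylcycloundeca-2,6-dien-1-yl acetate, via alkylborane 8 (not isolated)
Conditions: 9-BBN-H, THF, rt; then slow addition to PdCl2(dppf) (15 mol%; dppf = 1,1'-bis(diphenylphosphino)ferrocene), AsPh3, Cs2CO3, DMF/THF/H2O, rt to 45 °C, 2 mM
Reagents that add atoms: none
Why: 9-BBN hydroborates only the monosubstituted terminal alkene, and the intramolecular B-alkyl Suzuki–Miyaura coupling closes the 11-membered ring at C7–C8 with retention of the vinyl iodide geometry (6Z), oxidative addition to the vinyl iodide being much faster than ionisation of the hindered allylic acetate.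

**Step 6**
Reactants: 9 (1R,2E,4S,6Z)-4-[(tert-butyldimethylsilyl)oxy]-3,7,11,11-tetramethylcycloundeca-2,6-dien-1-yl acetate
Product: 10 (1R,2E,4S,6Z)-4-hydroxy-3,7,11,11-tetramethylcycloundeca-2,6-dien-1-yl acetate
Conditions: HF·pyridine, pyridine, THF, 0 °C to rt
Reagents that add atoms: none
Why: Buffered fluoride desilylation removes the secondary silyl ether without touching the hindered acetate or risking acyl migration.

**Step 7**
Reactants: 10 (1R,2E,4S,6Z)-4-hydroxy-3,7,11,11-tetramethylcycloundeca-2,6-dien-1-yl acetate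
Product: 12 (1R,2E,4S,6Z)-1-acetoxy-3,7,11,11-tetramethylcycloundeca-2,6-dien-4-yl 4-hydroxybenzoate (CNP0246761.4), via aryl acetate 11 (not isolated)
Conditions: 4-acetoxybenzoyl chloride, pyridine, DMAP (cat.), CH2Cl2, 0 °C to rt; then pyrrolidine, 0 °C
Reagents that add atoms: 4-acetoxybenzoyl chloride, CC(=O)Oc1ccc(cc1)C(Cl)=O
Why: DMAP-catalysed acylation of the free C4 alcohol with retention is followed by chemoselective aminolysis of the phenolic acetate, which is far more reactive towards pyrrolidine than the neopentyl-type alkyl acetate or the alkyl benzoate.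

**Compound list**
1 | 2,2-dimethylpent-4-enal | O=CC(C)(C)CC=C | starting material
2 | 1-methoxy-3,3-dimethylhexa-1,5-diene (E/Z mixture) | COC=CC(C)(C)CC=C | intermediate
3 | 3,3-dimethylhex-5-enal | O=CCC(C)(C)CC=C | intermediate
4 | (2S)-3,3-dimethyl-1-oxohex-5-en-2-yl acetate | CC(=O)O[C@H](C=O)C(C)(C)CC=C | intermediate
5 | (2E,4R)-4-acetoxy-2,5,5-trimethylocta-2,7-dienal | CC(=O)O[C@H](/C=C(\C)C=O)C(C)(C)CC=C | intermediate
6 | (3S,4E,6R)-6-acetoxy-3-[(tert-butyldimethylsilyl)oxy]-4,7,7-trimethyldeca-4,9-dienal | CC(=O)O[C@H](/C=C(\C)[C@@H](O[Si](C)(C)C(C)(C)C)CC=O)C(C)(C)CC=C | intermediate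
7 | (5R,6E,8S,10Z)-8-[(tert-butyldimethylsilyl)oxy]-11-iodo-4,4,7-trimethyldodeca-1,6,10-trien-5-yl acetate | CC(=O)O[C@H](/C=C(\C)[C@@H](O[Si](C)(C)C(C)(C)C)C/C=C(/C)I)C(C)(C)CC=C | intermediate
8 | (5R,6E,8S,10Z)-1-(9-borabicyclo[3.3.1]nonan-9-yl)-8-[(tert-butyldimethylsilyl)oxy]-11-iodo-4,4,7-trimethyldodeca-6,10-dien-5-yl acetate | CC(=O)O[C@H](/C=C(\C)[C@@H](O[Si](C)(C)C(C)(C)C)C/C=C(/C)I)C(C)(C)CCCB1C2CCCC1CCC2 | intermediate
9 | (1R,2E,4S,6Z)-4-[(tert-butyldimethylsilyl)oxy]-3,7,11,11-tetramethylcycloundeca-2,6-dien-1-yl acetate | CC(=O)O[C@@H]1/C=C(\C)[C@@H](O[Si](C)(C)C(C)(C)C)C/C=C(/C)CCCC1(C)C | intermediate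
10 | (1R,2E,4S,6Z)-4-hydroxy-3,7,11,11-tetramethylcycloundeca-2,6-dien-1-yl acetate | CC(=O)O[C@@H]1/C=C(\C)[C@@H](O)C/C=C(/C)CCCC1(C)C | intermediate
11 | (1R,2E,4S,6Z)-1-acetoxy-3,7,11,11-tetramethylcycloundeca-2,6-dien-4-yl 4-acetoxybenzoate | CC(=O)O[C@@H]1/C=C(\C)[C@@H](OC(=O)c2ccc(OC(C)=O)cc2)C/C=C(/C)CCCC1(C)C | intermediate
12 | (1R,2E,4S,6Z)-1-acetoxy-3,7,11,11-tetramethylcycloundeca-2,6-dien-4-yl 4-hydroxybenzoate | CC(=O)O[C@@H]1/C=C(\C)[C@@H](OC(=O)c2ccc(O)cc2)C/C=C(/C)CCCC1(C)C | target

**Step count and risks**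
Total steps: 7. Longest linear sequence: 7 (fully linear from 1).

Steps most likely to fail:

Step 2 (the proposed α-acetoxylation). Risks are N-acyloxylation of the amine catalyst, transfer of the wrong acyloxy group, and low selectivity at the neopentyl α-carbon. The fallback uses known chemistry and sets out from 3. D-Proline-catalysed α-aminoxylation with nitrosobenzene (CHCl3, 4 °C) gives (2S)-3,3-dimethyl-2-[(phenylamino)oxy]hex-5-enal F1. This is trapped in the same flask with 2-(triphenylphosphoranylidene)propanal to give (2E,4R)-2,5,5-trimethyl-4-[(phenylamino)oxy]octa-2,7-dienal F2. CuSO4·5H2O in MeOH at 0 °C cleaves the N–O bond to (2E,4R)-4-hydroxy-2,5,5-trimethylocta-2,7-dienal F3. Acetylation (Ac2O, pyridine, DMAP) then comes back to the route at 5, at a cost of two extra steps.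

Step 3 (IDPi aldehyde aldol on an α-branched, γ-acetoxy enal). Risks are low reactivity of the enal or erosion of catalyst control by the strong acid. The fallback sets out from 5 and switches from silylium Lewis-acid catalysis to enamine catalysis. A direct cross-aldol with acetaldehyde itself, catalysed by an α,α-diarylprolinol (enantiomer chosen for Si-face attack), gives (3S,4E,6R)-6-acetoxy-3-hydroxy-4,7,7-trimethyldeca-4,9-dienal F4. Silylation of the crude aldol with TBSOTf and 2,6-lutidine at −78 °C comes back to the route at 6.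

Step 5 (11-membered B-alkyl Suzuki macrocyclisation). Risks are oligomerisation, slow transmetalation at high dilution, and hydrolysis or ionisation of the allylic acetate under aqueous base. The fallback sets out from 7 and replaces the in-situ borane and aqueous base with a preformed organozinc under base-free Negishi conditions. Hydroboration–oxidation (9-BBN-H, then NaBO3·4H2O) gives (5R,6E,8S,10Z)-8-[(tert-butyldimethylsilyl)oxy]-1-hydroxy-11-iodo-4,4,7-trimethyldodeca-6,10-dien-5-yl acetate F5. Iodination (I2, PPh3, imidazole) gives (5R,6E,8S,10Z)-8-[(tert-butyldimethylsilyl)oxy]-1,11-diiodo-4,4,7-trimethyldodeca-6,10-dien-5-yl acetate F6. Zinc dust with LiCl in THF inserts selectively into the primary C–I bond to give the alkylzinc iodide of F6 F7. Pd(PPh3)4 at high dilution closes the ring and comes back to the route at 9.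

**Further compounds**
F1 | step 2 | (2S)-3,3-dimethyl-2-[(phenylamino)oxy]hex-5-enal | c1ccccc1NO[C@H](C=O)C(C)(C)CC=C
F2 | step 2 | (2E,4R)-2,5,5-trimethyl-4-[(phenylamino)oxy]octa-2,7-dienal | c1ccccc1NO[C@H](/C=C(\C)C=O)C(C)(C)CC=C
F3 | step 2 | (2E,4R)-4-hydroxy-2,5,5-trimethylocta-2,7-dienal | O[C@H](/C=C(\C)C=O)C(C)(C)CC=C
F4 | step 3 | (3S,4E,6R)-6-acetoxy-3-hydroxy-4,7,7-trimethyldeca-4,9-dienal | CC(=O)O[C@H](/C=C(\C)[C@@H](O)CC=O)C(C)(C)CC=C
F5 | step 5 | (5R,6E,8S,10Z)-8-[(tert-butyldimethylsilyl)oxy]-1-hydroxy-11-iodo-4,4,7-trimethyldodeca-6,10-dien-5-yl acetate | CC(=O)O[C@H](/C=C(\C)[C@@H](O[Si](C)(C)C(C)(C)C)C/C=C(/C)I)C(C)(C)CCCO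
F6 | step 5 | (5R,6E,8S,10Z)-8-[(tert-butyldimethylsilyl)oxy]-1,11-diiodo-4,4,7-trimethyldodeca-6,10-dien-5-yl acetate | CC(=O)O[C@H](/C=C(\C)[C@@H](O[Si](C)(C)C(C)(C)C)C/C=C(/C)I)C(C)(C)CCCI
F7 | step 5 | alkylzinc iodide of F6 (zinc inserted into the primary C–I bond) | CC(=O)O[C@H](/C=C(\C)[C@@H](O[Si](C)(C)C(C)(C)C)C/C=C(/C)I)C(C)(C)CCC[Zn]I
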